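## Structural features

The target consists of two six-membered rings joined by one C–C bond: ring A is an oxane (O1, C2–C6) and ring B a cyclohexane (C1′–C6′), with C2 of ring A bonded to C1′ of ring B. Ring A holds the quaternary ether carbon C2 (CH3, O1, C3, C1′; S), a secondary bromide at C5 (R) and a gem-dimethyl carbon C6, so O1 sits between two fully substituted carbons. Ring B holds a secondary chloride at C3′ (R) and, next to it, a tertiary bromide with a methyl group at C4′ (R); C1′ (S) is the fifth stereocentre. C2 and C1′ are adjacent across the inter-ring bond, C3′ and C4′ are adjacent, C5 is 1,4 to C2, and C1′ is 1,3 to C3′ and 1,4 to C4′. In the chairs, Br at C5 and ring B at C2 are equatorial and trans (C2–CH3 axial); the oxanyl group on C1′ is equatorial, and Cl (C3′) and Br (C4′) are trans-diaxial, Br cis and Cl trans to the oxanyl group. The fragile groups are the vicinal tertiary bromide/secondary chloride (elimination with bases, ionisation and halogen migration with Lewis acids) and the ring A ether (ionisation at C2 or C6 in strong acid). The real difficulty is ring B: the halogens sit opposite to the way a Br+/Cl− pair adds to a C3′=C4′ alkene, the face must be chosen relative to the remote C1′, and C1′ is hard to set next to C2 because its two ring arms differ only at their far end. The feature exploited is that C1′ is stereogenic only because C3′ and C5′ differ: with C4′ as a carbonyl carbon, ring B has a local mirror plane through C1′ and C4′, so C1′ and C3′ can be created together by one group- and face-selective chlorination at C3′, and C4′ then follows from C3′.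

## Logic of the disconnections

14 ⇒ 12 (through 13). The C4′–Br bond is cut. A tertiary bromide anti to an axial C3′–Cl bond is what capture of the C4′ cation by bromide gives, because the neighbouring chlorine bridges one face. This removes the most labile function, and both C4′ carbinol epimers converge. The forward step must ionise C4′–O without ionising the ring A ether.

12 ⇒ 11. The C4′–CH3 bond is cut, which turns C4′ into a carbonyl carbon and ring B into an α-chloro ketone. The gain is that the C–Cl bond now sits α to a carbonyl, where it can be made by substitution of a C–H bond, not by addition to an alkene. The forward addition must outrun enolisation at C3′.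

11 ⇒ 9 (through 10). The C3′–Cl bond is cut; this is the key disconnection. Without the chlorine, ring B has a local mirror plane through C1′ and C4′, so two stereocentres (C1′, C3′) and the whole regiochemical problem of the dihalide disappear at once, leaving only C2 and C5. The forward step must select one of two α-methylene groups and the axial face; a chiral amine catalyst and the stereoelectronics of the enamine are asked to do this together.

9 ⇒ 8 ⇒ 4 + 6 (through 7). The C2–C1′ bond is cut, with C2 as the cationic carbon of a cyclic oxocarbenium ion and ring B as a vinylogous enol ether. The union is convergent, C2 is set by relay from C5, and C1′ need not be controlled because saturation of 8 removes its stereogenicity. The forward step requires attack through the terminal carbon of 6 and on the face of 7 opposite to bromine.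

4 ⇒ 3 ⇒ 2 ⇒ 1. The C2–OCH3 bond, the C5–Br bond and the epoxide oxygen are removed in turn. A single catalytic asymmetric step on an achiral commodity ketone then supplies C5, from which C2 is relayed. The forward opening must place bromide on the secondary carbon with inversion and must not ionise the tertiary one.

6 ⇒ 5. The O–Si bond is cut. The forward silylation must give the linearly conjugated dienol ether.

## Other disconnections considered

Alternative 1: This is the first plan that comes to mind. It cuts C6–O and C5–Br of ring A and both C–halogen bonds of ring B, and starts from commercial (−)-α-bisabolol A1, which already carries C2 and C1′. The forward steps are a bromonium-induced 6-endo etherification (for example with Et2SBr·SbCl5Br) to the bromo ether A2, then addition of electrophilic bromine and chloride across C3′=C4′. The target is the diaxial adduct with Cl on the secondary and Br on the tertiary carbon, Br cis to the oxanyl group. It can only arise from the bromonium ion on the cis face opened at its less substituted carbon. The bromonium ion on the other face is opened at the tertiary carbon in a channel that is both diaxial and Markovnikov, and this leads to the constitutional isomer A3. Bromonium formation is reversible, so the faster channel should drain the material and A3 is expected to dominate; no element in A2 controls the face. The chosen plan fixes the constitution by making C–Cl α to a carbonyl and C–Br by cation capture, at the cost of more steps.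

Alternative 2: The same C2–C1′ bond is cut, but the union of 7 with 6 is asked to set C2 and C1′ together, giving the single enone epimer A4. Conjugate hydrosilylation of A4 and chlorination of the regiodefined silyl enol ether would then give 11 without a chiral amine. In the open transition state, however, the prochiral terminal carbon of 6 must distinguish the CH3 group on the cationic carbon from the ring CH2 (C3). These are of similar size and offer no polar or chelating handle, so low simple diastereoselection is expected. The chosen plan costs no extra step: it hydrogenates the epimer mixture to the locally symmetric 9 and moves the decision to a catalyst-controlled event.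

Alternative 3: A temporary ether bridge is used. C4′–Br is cut and C4′ is reconnected to the oxygen on C2. Forward, chloroetherification of A1 across C3′=C4′ with its tertiary hydroxyl would give the bridged chloro ether A5, with Cl forced onto C3′ anti to the bridge. A bromonium ion on the side-chain alkene would then be captured by the bridging oxygen, and the resulting oxonium ion would fragment at C4′–O with chloronium assistance and take up bromide at C4′, giving 14 in two steps. The plan is short but rests on two unsupported selectivities in a row. In the first step the side-chain alkene of A1 can close unstrained five- and six-membered ethers, whereas A5 needs a boat with an axial substituent. In the second step the oxonium ion would carry three fully substituted carbons and competes with 5-exo closure. The chosen plan uses only separately precedented reaction types.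

Key step: step 7

Assumption: the antipode of the chiral catalyst of step 1 is named for the sense of induction that the route requires; should it induce the opposite sense, its mirror image is used with no other change. In step 7, the catalyst enantiomer that gives 11 is meant.

## Route

Step 1
Reactants: 1 6-methylhept-5-en-2-one
Product: 2 4-[(2S)-3,3-dimethyloxiran-2-yl]butan-2-one
Conditions: 1,2:4,5-di-O-isopropylidene-β-L-erythro-2,3-hexodiulo-2,6-pyranose (enantiomer of the Shi ketone, 30 mol%), Oxone (2KHSO5·KHSO4·K2SO4), K2CO3, n-Bu4NHSO4, MeCN/CH2(OMe)2–aq. Na2B4O7/Na2EDTA, 0 °C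
Reagents that add atoms: potassium peroxymonosulfate (the oxidant of Oxone), [K+].[O-]S(=O)(=O)OO
Why: Shi asymmetric epoxidation: the chiral dioxirane formed from the ketone catalyst and KHSO5 transfers oxygen to the electron-rich trisubstituted alkene through a spiro transition state, and the catalyst antipode is chosen so that the CH carbon becomes S. The unactivated methyl ketone of 1 forms a dioxirane far more slowly than the catalyst, so an achiral background path should be minor.

Step 2
Reactants: 2 4-[(2S)-3,3-dimethyloxiran-2-yl]butan-2-one
Product: 3 (5R)-5-bromo-6-hydroxy-6-methylheptan-2-one (in equilibrium with its cyclic hemiketal (5R)-5-bromo-2,6,6-trimethyloxan-2-ol)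
Conditions: Li2NiBr4 (1.5 equiv), THF, 0 °C → rt; then H2O (pH 7)
Reagents that add atoms: dilithium tetrabromonickelate, [Li+].[Li+].[Ni+2].[Br-].[Br-].[Br-].[Br-]
Why: Epoxide opening by a soft, non-acidic bromide source: SN2 attack at the less substituted epoxide carbon with inversion turns the S epoxide carbon into the R bromide and leaves the tertiary oxygen in place. The absence of a Brønsted or strong Lewis acid suppresses opening at the tertiary carbon.

Step 3
Reactants: 3 (5R)-5-bromo-6-hydroxy-6-methylheptan-2-one
Product: 4 (5R)-5-bromo-2-methoxy-2,6,6-trimethyloxane (both C2 anomers)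
Conditions: MeOH, pyridinium p-toluenesulfonate (5 mol%), 3 Å molecular sieves, rt
Reagents that add atoms: methanol, CO
Why: Acid-catalysed ketalisation: the δ-hydroxy ketone closes to the six-membered hemiketal (helped by the gem-dimethyl group, Thorpe–Ingold effect) and exchanges OH for OCH3. The anomer ratio is irrelevant because C2 becomes planar in step 5, and C5 is not touched.

Step 4
Reactants: 5 cyclohex-2-en-1-one
Product: 6 (cyclohexa-1,3-dien-1-yloxy)trimethylsilane
Conditions: Me3SiCl, Et3N, DMF, 90 °C; pentane extraction, fractional distillation
Reagents that add atoms: chlorotrimethylsilane, C[Si](C)(C)Cl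
Why: O-silylation of the enone under equilibrating conditions (amine hydrochloride, heat) should favour the linearly conjugated 1-silyloxy-1,3-diene, in which the oxygen lone pair is conjugated with both double bonds. Any cross-conjugated 2-silyloxy isomer is removed by distillation.

Step 5
Reactants: 4 (5R)-5-bromo-2-methoxy-2,6,6-trimethyloxane; 6 (cyclohexa-1,3-dien-1-yloxy)trimethylsilane
Product: 8 4-[(2S,5R)-5-bromo-2,6,6-trimethyloxan-2-yl]cyclohex-2-en-1-one (both epimers at C4 of the enone), via oxocarbenium triflate 7 (not isolated)
Conditions: Me3SiOTf (10 mol%), CH2Cl2, −78 °C; then aq. NaHCO3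
Reagents that add atoms: none
Why: Vinylogous Mukaiyama addition: Me3SiOTf ionises the ketal to the cyclic oxocarbenium ion 7, which is attacked by the terminal carbon of the silyl dienol ether, the position that leads directly to the conjugated enone, and loss of the silyl group regenerates the catalyst. In the half-chair of 7 the C5–Br bond should prefer the pseudoaxial position (closer to the cationic carbon, gauche to only one C6 methyl group), and the nucleophile enters along the axial trajectory of the chair-like transition state on the face opposite to bromine, so ring B ends trans to Br (2S). The configuration at C4 of the enone is not controlled and is erased in step 6.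

Step 6
Reactants: 8 4-[(2S,5R)-5-bromo-2,6,6-trimethyloxan-2-yl]cyclohex-2-en-1-one
Product: 9 4-[(2S,5R)-5-bromo-2,6,6-trimethyloxan-2-yl]cyclohexan-1-one
Conditions: H2 (1 atm), RhCl(PPh3)3 (5 mol%), PhMe, rt
Reagents that add atoms: none
Why: Homogeneous hydrogenation of the disubstituted enone double bond; the rhodium–phosphine catalyst should leave the secondary C–Br bond and the ether untouched. Both epimers of 8 converge on 9, in which C1′ lies on the local mirror plane of ring B and is no longer stereogenic.

Step 7
Reactants: 9 4-[(2S,5R)-5-bromo-2,6,6-trimethyloxan-2-yl]cyclohexan-1-one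
Product: 11 (2R,4S)-4-[(2S,5R)-5-bromo-2,6,6-trimethyloxan-2-yl]-2-chlorocyclohexan-1-one, via enamine 10 (not isolated)
Conditions: N-chlorosuccinimide (1.05 equiv), trans-4,5-diphenylimidazolidine (20 mol%, its enantiomer chosen for the (2R,4S)-chloro ketone), 2-nitrobenzoic acid (20 mol%), MeCN, −24 °C
Reagents that add atoms: N-chlorosuccinimide, ClN1C(=O)CCC1=O
Why: The secondary amine condenses with the ketone to an iminium ion in fast equilibrium with the two regioisomeric enamines (toward C3′ or C5′); N-chlorosuccinimide transfers Cl+ to the enamine β-carbon, and hydrolysis of the α-chloro iminium ion releases 11 and the catalyst. The closest known reaction types are the amine-catalysed enantioselective α-chlorination of cyclohexanones with N-chlorosuccinimide and the enamine-mediated desymmetrisation of 4-substituted cyclohexanones by α-heterofunctionalisation. No ring is closed. The C–Cl stereocentre (C3′) is controlled by the catalyst, whose C2-symmetric diphenyl framework shields one face of either enamine so that chlorine is delivered with one absolute sense (R). C1′ is controlled by substrate and catalyst in concert: with the bulky oxanyl group locked equatorial, the stereoelectronically required axial attack coincides with the catalyst-exposed face only in enamine 10, so this enamine reacts (Curtin–Hammett), chlorine ends axial and trans to the oxanyl group, and this choice of methylene group makes C1′ stereogenic (S). The step needs selection of one of two α-methylene groups, axial over equatorial delivery, mono- over dichlorination, and no epimerisation of the axial chloride. These are secured by the catalyst (group and face), the conformational lock from the quaternary C2 substituent (axial path), the lower enamine-forming ability of the α-chloro ketone, and the low temperature with near-stoichiometric reagent; the stereocentres of ring A are too remote to interfere.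

Step 8
Reactants: 11 (2R,4S)-4-[(2S,5R)-5-bromo-2,6,6-trimethyloxan-2-yl]-2-chlorocyclohexan-1-one
Product: 12 (1S,2R,4S)-4-[(2S,5R)-5-bromo-2,6,6-trimethyloxan-2-yl]-2-chloro-1-methylcyclohexan-1-ol
Conditions: MeMgBr (1.3 equiv), Et2O, −78 °C; cold aq. NH4Cl
Reagents that add atoms: methylmagnesium bromide, C[Mg]Br
Why: Grignard addition to the activated α-chloro ketone; attack anti to the axial C–Cl bond along the axial trajectory (polar and torsional control) should place CH3 axial and OH equatorial, cis to Cl, an arrangement that cannot close to an epoxide. The low temperature should prevent enolisation at C3′ and the semipinacol shift, and the configuration at C4′ is of no consequence because both epimers give the same cation in step 9.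

Step 9
Reactants: 12 (1S,2R,4S)-4-[(2S,5R)-5-bromo-2,6,6-trimethyloxan-2-yl]-2-chloro-1-methylcyclohexan-1-ol
Product: 14 (2S,5R)-5-bromo-2-[(1S,3R,4R)-4-bromo-3-chloro-4-methylcyclohexyl]-2,6,6-trimethyloxane (target), via tertiary carbocation 13 (not isolated)
Conditions: Me3SiBr (2 equiv), CH2Cl2, −20 → 0 °C
Reagents that add atoms: bromotrimethylsilane, C[Si](C)(C)Br
Why: Unimolecular substitution of the tertiary alcohol by bromide (silylation, then ionisation by the HBr formed). In cation 13 the axial C3′–Cl bond is aligned with the empty orbital and bridges the lower face (chloronium character), so bromide should attack C4′ from the opposite face along the axial direction. Attack at the tertiary carbon and trans-diaxial opening (Fürst–Plattner) coincide, which gives Br axial and cis to the oxanyl group with CH3 equatorial (4′R).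

## Compound list

1 | 6-methylhept-5-en-2-one | CC(=O)CCC=C(C)C | starting material
2 | 4-[(2S)-3,3-dimethyloxiran-2-yl]butan-2-one | CC(=O)CC[C@@H]1OC1(C)C | intermediate
3 | (5R)-5-bromo-6-hydroxy-6-methylheptan-2-one (open form of the hemiketal (5R)-5-bromo-2,6,6-trimethyloxan-2-ol) | CC(=O)CC[C@@H](Br)C(C)(C)O | intermediate
4 | (5R)-5-bromo-2-methoxy-2,6,6-trimethyloxane, both C2 anomers | COC1(C)CC[C@@H](Br)C(C)(C)O1 | intermediate
5 | cyclohex-2-en-1-one | O=C1C=CCCC1 | starting material
6 | (cyclohexa-1,3-dien-1-yloxy)trimethylsilane | C[Si](C)(C)OC1=CC=CCC1 | intermediate
7 | (3R)-3-bromo-2,2,6-trimethyl-2,3,4,5-tetrahydropyrylium trifluoromethanesulfonate (not isolated) | CC1=[O+]C(C)(C)[C@H](Br)CC1.[O-]S(=O)(=O)C(F)(F)F | intermediate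
8 | 4-[(2S,5R)-5-bromo-2,6,6-trimethyloxan-2-yl]cyclohex-2-en-1-one, both C4 epimers | CC1(C)O[C@](C)(C2CCC(=O)C=C2)CC[C@H]1Br | intermediate
9 | 4-[(2S,5R)-5-bromo-2,6,6-trimethyloxan-2-yl]cyclohexan-1-one | CC1(C)O[C@](C)(C2CCC(=O)CC2)CC[C@H]1Br | intermediate
10 | trans-1-{(4S)-4-[(2S,5R)-5-bromo-2,6,6-trimethyloxan-2-yl]cyclohex-1-en-1-yl}-4,5-diphenylimidazolidine (not isolated; the catalyst unit, a single enantiomer, is drawn without its configuration) | CC1(C)O[C@](C)([C@H]2CCC(N3CNC(c4ccccc4)C3c3ccccc3)=CC2)CC[C@H]1Br | intermediate
11 | (2R,4S)-4-[(2S,5R)-5-bromo-2,6,6-trimethyloxan-2-yl]-2-chlorocyclohexan-1-one | CC1(C)O[C@](C)([C@H]2CCC(=O)[C@H](Cl)C2)CC[C@H]1Br | intermediate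
12 | (1S,2R,4S)-4-[(2S,5R)-5-bromo-2,6,6-trimethyloxan-2-yl]-2-chloro-1-methylcyclohexan-1-ol | CC1(C)O[C@](C)([C@H]2CC[C@@](O)(C)[C@H](Cl)C2)CC[C@H]1Br | intermediate
13 | (2R,4S)-4-[(2S,5R)-5-bromo-2,6,6-trimethyloxan-2-yl]-2-chloro-1-methylcyclohexan-1-ylium bromide (not isolated) | CC1(C)O[C@](C)([C@H]2CC[C+](C)[C@H](Cl)C2)CC[C@H]1Br.[Br-] | intermediate
14 | (2S,5R)-5-bromo-2-[(1S,3R,4R)-4-bromo-3-chloro-4-methylcyclohexyl]-2,6,6-trimethyloxane | CC1(C)O[C@](C)([C@H]2CC[C@@](C)(Br)[C@H](Cl)C2)CC[C@H]1Br | target

## Step count and least certain steps

Total step count: 9. Longest linear sequence: 8 steps (steps 1, 2, 3, 5, 6, 7, 8, 9); step 4 prepares the second fragment.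

Step 7 (key step). The most likely failure is incomplete discrimination between the two α-methylene groups and between axial and equatorial delivery of chlorine, because the existing stereocentres are four bonds away and only the catalyst differentiates the two enamines. Over-chlorination and epimerisation of the axial chloride through re-enolisation are secondary concerns. The fallback sets out from 9 and comes back at 11, and separates the two events. Enantiotopic-group-selective deprotonation of 9 with lithium (R,R)-bis(1-phenylethyl)amide, LiN[CH(CH3)Ph]2 (or its mirror image, chosen as for the catalyst), with LiCl and Me3SiCl in THF at −100 °C should give trimethyl({(4S)-4-[(2S,5R)-5-bromo-2,6,6-trimethyloxan-2-yl]cyclohex-1-en-1-yl}oxy)silane F1. This silyl enol ether is purified and then chlorinated with N-chlorosuccinimide (CH2Cl2, −78 → 0 °C); axial attack on the half-chair delivers 11.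

Step 5. The most likely failure is loss of regiocontrol on the nucleophile side: attack through the α-carbon of 6, or carry-over of cross-conjugated silyl dienol ether from step 4, would join ring B through the wrong carbon. Proton loss from 7 to an enol ether that then adds to a second cation is a further risk. Erosion of facial selectivity at C2 is the stereochemical risk, because both chair-like approaches pass an axial methyl group on C6. The fallback sets out from 4 and comes back at 8, and uses a ring B synthon with only one nucleophilic carbon followed by a Stork–Danheiser transposition. Commercial 3-ethoxycyclohex-2-en-1-one F2 is converted with LiN(iPr)2 and Me3SiCl (THF, −78 °C) into 1-ethoxy-3-(trimethylsilyloxy)cyclohexa-1,3-diene F3. Union with 4 (Me3SiOTf, CH2Cl2, −78 °C; the more reactive nucleophile also permits the lowest temperature) should give 6-[(2S,5R)-5-bromo-2,6,6-trimethyloxan-2-yl]-3-ethoxycyclohex-2-en-1-one F4. Reduction with iBu2AlH (PhMe, −78 °C) to 6-[(2S,5R)-5-bromo-2,6,6-trimethyloxan-2-yl]-3-ethoxycyclohex-2-en-1-ol F5 and treatment with dilute aqueous HCl then give 8.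

Step 2. The most likely failure is competing opening at the tertiary carbon (any adventitious acid shifts the reaction that way) and slow substitution at a secondary carbon flanked by a fully substituted one, with participation of the ketone oxygen as a further leak. This costs yield and, if ionisation intervenes, enantiomeric purity at C5. The fallback sets out from 1 and comes back at 11; it makes the C–Br bond with electrophilic bromine and defers the resolution to the key step. Bromohydrin formation on 1 (N-bromosuccinimide, THF/H2O, 0 °C; water enters at the tertiary carbon) gives racemic 3, that is 3 together with (5S)-5-bromo-6-hydroxy-6-methylheptan-2-one F6. Steps 3, 5 and 6 are run on the racemate, so 4, 8 and 9 are accompanied by (5S)-5-bromo-2-methoxy-2,6,6-trimethyloxane F7, 4-[(2R,5S)-5-bromo-2,6,6-trimethyloxan-2-yl]cyclohex-2-en-1-one F8 and 4-[(2R,5S)-5-bromo-2,6,6-trimethyloxan-2-yl]cyclohexan-1-one F9. In step 7 the catalyst should install the same (2R,4S) pattern on ring B of both enantiomers, so 11 is accompanied by its diastereomer (2R,4S)-4-[(2R,5S)-5-bromo-2,6,6-trimethyloxan-2-yl]-2-chlorocyclohexan-1-one F10. The two differ in the relation between the adjacent centres C2 and C1′ and should be separable by chromatography, at the price of half the material.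

Step 9. The most likely failure is competing ionisation of the ring A ether, whose oxygen is flanked by two fully substituted carbons while the C4′ carbinol is deactivated by the β-chlorine. Elimination from cation 13, or its capture by the ring A oxygen across ring B, are further risks. The fallback sets out from 11 and comes back at 14, and generates the same cation from an alkene at much lower temperature. Me3SiCH2MgCl (Et2O, −78 °C) adds to 11 to give (2R,4S)-4-[(2S,5R)-5-bromo-2,6,6-trimethyloxan-2-yl]-2-chloro-1-[(trimethylsilyl)methyl]cyclohexan-1-ol F11. Anhydrous HBr (2.2 equiv, CH2Cl2, −78 °C) effects the Peterson elimination, made easy by the β-silyl group, to (2S,5R)-5-bromo-2-[(1S,3R)-3-chloro-4-methylidenecyclohexyl]-2,6,6-trimethyloxane F12. The second equivalent of HBr then adds in the Markovnikov sense (−78 → −30 °C) through the bridged cation 13 to give 14.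

## Further compounds

F1 | step 7 | trimethyl({(4S)-4-[(2S,5R)-5-bromo-2,6,6-trimethyloxan-2-yl]cyclohex-1-en-1-yl}oxy)silane | CC1(C)O[C@](C)([C@H]2CCC(O[Si](C)(C)C)=CC2)CC[C@H]1Br
F2 | step 5 | 3-ethoxycyclohex-2-en-1-one (purchased) | CCOC1=CC(=O)CCC1
F3 | step 5 | 1-ethoxy-3-(trimethylsilyloxy)cyclohexa-1,3-diene | CCOC1=CC(O[Si](C)(C)C)=CCC1
F4 | step 5 | 6-[(2S,5R)-5-bromo-2,6,6-trimethyloxan-2-yl]-3-ethoxycyclohex-2-en-1-one, both C6 epimers | CCOC1=CC(=O)C(CC1)[C@]2(C)CC[C@@H](Br)C(C)(C)O2
F5 | step 5 | 6-[(2S,5R)-5-bromo-2,6,6-trimethyloxan-2-yl]-3-ethoxycyclohex-2-en-1-ol, mixture at C1 and C6 | CCOC1=CC(O)C(CC1)[C@]2(C)CC[C@@H](Br)C(C)(C)O2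
F6 | step 2 | (5S)-5-bromo-6-hydroxy-6-methylheptan-2-one | CC(=O)CC[C@H](Br)C(C)(C)O
F7 | step 2 | (5S)-5-bromo-2-methoxy-2,6,6-trimethyloxane, both C2 anomers | COC1(C)CC[C@H](Br)C(C)(C)O1
F8 | step 2 | 4-[(2R,5S)-5-bromo-2,6,6-trimethyloxan-2-yl]cyclohex-2-en-1-one, both C4 epimers | CC1(C)O[C@@](C)(C2CCC(=O)C=C2)CC[C@@H]1Br
F9 | step 2 | 4-[(2R,5S)-5-bromo-2,6,6-trimethyloxan-2-yl]cyclohexan-1-one | CC1(C)O[C@@](C)(C2CCC(=O)CC2)CC[C@@H]1Br
F10 | step 2 | (2R,4S)-4-[(2R,5S)-5-bromo-2,6,6-trimethyloxan-2-yl]-2-chlorocyclohexan-1-one | CC1(C)O[C@@](C)([C@H]2CCC(=O)[C@H](Cl)C2)CC[C@@H]1Br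
F11 | step 9 | (2R,4S)-4-[(2S,5R)-5-bromo-2,6,6-trimethyloxan-2-yl]-2-chloro-1-[(trimethylsilyl)methyl]cyclohexan-1-ol, both C1 epimers | CC1(C)O[C@](C)([C@H]2CCC(O)(C[Si](C)(C)C)[C@H](Cl)C2)CC[C@H]1Br
F12 | step 9 | (2S,5R)-5-bromo-2-[(1S,3R)-3-chloro-4-methylidenecyclohexyl]-2,6,6-trimethyloxane | CC1(C)O[C@](C)([C@H]2CCC(=C)[C@H](Cl)C2)CC[C@H]1Br
A1 | alternative 1 | (2S)-6-methyl-2-[(1S)-4-methylcyclohex-3-en-1-yl]hept-5-en-2-ol, (−)-α-bisabolol | CC1=CC[C@H](CC1)[C@](C)(CCC=C(C)C)O
A2 | alternative 1 | (2S,5R)-5-bromo-2,6,6-trimethyl-2-[(1S)-4-methylcyclohex-3-en-1-yl]oxane | CC1(C)O[C@](C)([C@H]2CCC(C)=CC2)CC[C@H]1Br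
A3 | alternative 1 | (2S,5R)-5-bromo-2-[(1S,3R,4R)-3-bromo-4-chloro-4-methylcyclohexyl]-2,6,6-trimethyloxane | CC1(C)O[C@](C)([C@H]2CC[C@@](C)(Cl)[C@H](Br)C2)CC[C@H]1Br
A4 | alternative 2 | (4S)-4-[(2S,5R)-5-bromo-2,6,6-trimethyloxan-2-yl]cyclohex-2-en-1-one | CC1(C)O[C@](C)([C@H]2CCC(=O)C=C2)CC[C@H]1Br
A5 | alternative 3 | (1R,3S,4S,6R)-6-chloro-1,3-dimethyl-3-(4-methylpent-3-en-1-yl)-2-oxabicyclo[2.2.2]octane | C[C@]1(CC[C@H]2C[C@H]1Cl)O[C@@]2(C)CCC=C(C)C
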